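The numbers of this flask are assumed, and the outcome is calculated.

The ratio we follow through these set-ups is target still standing at the end per target formed.

in all of them: free catalyst 0.60 mM
- winter: starting material 0.30 M (fed, over 4.80 min); partner 0.180 M; time 6.0 min; all but starting material at the start; starting material goes in evenly over 4.80 min, the run ends at 6.0 min
- autumn: starting material 0.30 M; partner 0.180 M (fed, over 4.80 min); time 6.0 min; all but partner at the start; partner goes in evenly over 4.80 min, the run ends at 6.0 min
- spring: starting material 0.30 M; partner 0.180 M; time 6.0 min; everything together in a closed stirred flask, run for 6.0 min
- summer: starting material 0.30 M; partner 0.180 M; one stirred flow tank at steady state, fed with the mixture as stated, mean residence time 6.0 min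

    catalyst intermediate B → released group + catalyst intermediate C (k1 = 4.6 /s)
    catalyst intermediate C ⇌ free catalyst + target (K2 = 1.4 M, k2 = 2.6 /s)
    target ⇌ isomer of the product (K3 = 1.3, k3 = 0.0017 /s)
    partner + catalyst intermediate A ⇌ catalyst intermediate B (K4 = 270 /M, k4 = 390 /M/s)
    starting material + free catalyst ⇌ catalyst intermediate A (K5 = 0.69 /M, k5 = 13 /M/s)

1. the set-up with the highest amount of target at the outlet or at the end, in percent of the starting material put in ("none" if the first two lie within 2 percentage points) (winter / autumn / spring / summer / none)
2. amount of target at the outlet or at the end, in percent of the starting material put in, winter
3. amount of target at the outlet or at the end, in percent of the starting material put in, autumn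
4. amount of target at the outlet or at the end, in percent of the starting material put in, spring
5. amount of target at the outlet or at the end, in percent of the starting material put in, summer

- the stated concentrations are those of everything mixed, before any reaction; amounts are the same in each set-up
- the feed brings no volume worth counting
- run time (winter): 6.0 min

We keep the books for spring, in percent of the starting material put in. Partner is the limiting reagent, its charge 0.180 M being less than the 0.30 M of starting material, so the account opens at 60.0%. The forms of the catalyst together hold 0.200%, which we drop.

The first entry is what passes through the catalyst. We reckon one turn of the cycle as the sum of the wait in step 1, the wait in step 2, and the two binding waits, and the binding waits carry a factor for the intermediates falling back. We leave out the return of target into catalyst intermediate C. At the charged amounts: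

turn = 0.968 s

pass = c(partner) × turn / c(free catalyst) = 4.84 min

That is shorter than the run of 6.0 min, but the turn lengthens as the reagents fall, so we reckon two legs, each at its midpoint.

first leg, to half of the partner: c(partner) = 0.135 M, turn = 1.07 s, taking 2.68 min

second leg, the time left: c(partner) = 0.0450 M, turn = 1.80 s, passing 0.0665 M

So 0.156 M is formed, which is 52.2%, and 7.80% stays as partner.

The second entry splits what was formed between target and isomer. Step 3 relaxes, forward and back together, with a time of 5.54 min, and its equilibrium share of target is 43.5%. For product formed evenly through a run, the excess above that share survives on average as 61.1%. This gives the kept share, the fraction of evenly formed target still standing as target at the end: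

kept share = equilibrium share + (remainder) × survival = 78.0%

The books then close with 40.7% as target and 11.5% as isomer. The first leg runs faster than the second, so formation is early rather than even, and we take our target entry as somewhat high.

The forecast, higher for spring at 39% than for winter at 33.8%, autumn at 35.3% and summer at 29.9%, and lower than our entry, held that “a 6 min run does not quite finish it”.

The flasks give 33.4% in winter, 35.2% in autumn, 39.0% in spring and 29.8% in summer, so spring stands highest. Spring ends with 47.9% of its starting material, so 52.1% has been used, and the target is 74.9% of that, a reading below the kept share of 78.0%. Autumn, where partner goes in evenly, ends with 55.4% of its starting material. The kept share times the 44.6% used there gives 34.8%, and autumn's flask holds 35.2%.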